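The bond between the carbinol carbon C1 and C4 of ring A, the 2,4-disubstituted oxazole, is the disconnection. The side chain from C2 to C6 is a 2-deoxy-L-fucose unit whose C3, C4 and C5 hydroxyls and C6 methyl already have the required configurations, so this sugar enters whole as an open-chain S-ethyl thioester with three silyl ethers. One base-free palladium-catalysed, copper-mediated acyl coupling joins it to the 4-boronic acid of the bisoxazole and gives the C1 ketone. Catalyst-controlled transfer hydrogenation then sets C1 and leaves its hydroxyl as the only one free for the fatty acyl group.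

Key step: step 11

Remark: the chain is numbered C1 (carbinol on ring A) to C6 (methyl), ring A is the 2,4-disubstituted oxazole and ring B the 5-substituted one; the target is (1R,3S,4R,5S), and C3 to C5 are those of 2-deoxy-L-fucose with no inversion. The triol carries three identical TBS ethers (one silylation, no regiochemical question, one fluoride step at the end). Boron is used as the free boronic acid because carboxylate-assisted transfer from a pinacol ester is slow; the pinacol ester is kept as its storable precursor.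

Step 1
Reactants: 1 L-fucose
Product: 4 di-O-acetyl-L-fucal, via L-fucose tetraacetate 2 (not isolated), via acetobromo-L-fucose 3 (not isolated)
Conditions: Ac2O, 33% HBr/AcOH, rt; then Zn dust, CuSO4·5H2O, NaOAc, AcOH/H2O, 0 °C to rt
Reagents that add atoms: acetic anhydride, CC(=O)OC(C)=O
Why: One-pot peracetylation, anomeric bromination and zinc-mediated reductive 1,2-elimination (Fischer–Zach glycal synthesis) remove only O1 and O2, so C3, C4 and C5 keep the sugar configuration.

Step 2
Reactants: 4 di-O-acetyl-L-fucal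
Product: 5 L-fucal
Conditions: NaOMe (cat.), MeOH, rt
Reagents that add atoms: none
Why: Zemplén transesterification should remove both acetates under conditions to which the enol ether is inert.

Step 3
Reactants: 5 L-fucal
Product: 7 2-deoxy-L-fucose propane-1,3-diyl dithioacetal, via 2-deoxy-L-fucose 6 (not isolated)
Conditions: 1 M aq. HCl, 0 °C to rt; then HS(CH2)3SH, conc. HCl, 0 °C
Reagents that add atoms: propane-1,3-dithiol, SCCCS
Why: Acid-catalysed Markovnikov hydration of the glycal gives the 2-deoxy sugar, which Fischer dithioacetalisation should open to the acyclic 1,3-dithiane without involving any stereocentre.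

Step 4
Reactants: 7 2-deoxy-L-fucose propane-1,3-diyl dithioacetal
Product: 8 3,4,5-tri-O-TBS dithiane
Conditions: TBSOTf, 2,6-lutidine, CH2Cl2, 0 °C to rt
Reagents that add atoms: tert-butyldimethylsilyl triflate, CC(C)(C)[Si](C)(C)OS(=O)(=O)C(F)(F)F
Why: Exhaustive silylation of the three secondary hydroxyls with the silyl triflate needs no regiocontrol and leaves the dithiane untouched.

Step 5
Reactants: 8 3,4,5-tri-O-TBS dithiane
Product: 9 (3S,4R,5S)-3,4,5-tris(tert-butyldimethylsilyloxy)hexanal
Conditions: I2, NaHCO3, acetone/H2O, 0 °C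
Reagents that add atoms: water, O
Why: Iodine-promoted hydrolytic cleavage of the dithiane in bicarbonate buffer should release the aldehyde without acid or base strong enough to eliminate the C3 silyloxy group.

Step 6
Reactants: 9 (3S,4R,5S)-3,4,5-tris(tert-butyldimethylsilyloxy)hexanal
Product: 10 (3S,4R,5S)-3,4,5-tris(tert-butyldimethylsilyloxy)hexanoic acid
Conditions: NaClO2, NaH2PO4, 2-methylbut-2-ene, t-BuOH/H2O, rt
Reagents that add atoms: sodium chlorite, [Na+].[O-]Cl=O
Why: Pinnick oxidation converts the aldehyde to the acid near pH 4, where silyl ethers and the β-silyloxy carbonyl unit are stable.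

Step 7
Reactants: 10 (3S,4R,5S)-3,4,5-tris(tert-butyldimethylsilyloxy)hexanoic acid
Product: 11 S-ethyl (3S,4R,5S)-3,4,5-tris(tert-butyldimethylsilyloxy)hexanethioate
Conditions: EtSH, DCC, DMAP (cat.), CH2Cl2, 0 °C to rt
Reagents that add atoms: ethanethiol, CCS
Why: Steglich-type carbodiimide thioesterification should proceed cleanly because C2 is a methylene and nothing can epimerise.

Step 8
Reactants: 12 5-(chloromethyl)oxazole; 13 2,4-dibromooxazole
Product: 15 4-bromo-2-(oxazol-5-ylmethyl)oxazole, via oxazol-5-ylmethylzinc chloride 14 (not isolated)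
Conditions: Zn dust, LiCl, THF, rt; then 13, Pd(PPh3)4 (cat.), THF, rt to 50 °C
Reagents that add atoms: none
Why: LiCl-assisted zinc insertion gives the heterobenzylic zinc chloride, and Negishi coupling should take place at the C2–Br bond of 13, which lies between O and N and adds to zerovalent palladium much faster than C4–Br, as in the 2,4-dihalothiazole series.

Step 9
Reactants: 15 4-bromo-2-(oxazol-5-ylmethyl)oxazole
Product: 16 2-(oxazol-5-ylmethyl)oxazol-4-yl pinacol boronate
Conditions: B2pin2, PdCl2(dppf) (cat.), KOAc, 1,4-dioxane, 85 °C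
Reagents that add atoms: bis(pinacolato)diboron, CC1(C)OB(OC1(C)C)B1OC(C)(C)C(C)(C)O1
Why: Miyaura borylation replaces the ring A C4 bromide under acetate conditions too mild to deprotonate the bridging CH2 or ring B C2–H.

Step 10
Reactants: 16 2-(oxazol-5-ylmethyl)oxazol-4-yl pinacol boronate
Product: 17 [2-(oxazol-5-ylmethyl)oxazol-4-yl]boronic acid
Conditions: NaIO4, NH4OAc, acetone/H2O, rt
Reagents that add atoms: water, O
Why: Hydrolysis of the boronate is driven by periodate cleavage of the released pinacol and should give the free boronic acid, which is taken on without storage.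

Step 11
Reactants: 11 S-ethyl (3S,4R,5S)-3,4,5-tris(tert-butyldimethylsilyloxy)hexanethioate; 17 [2-(oxazol-5-ylmethyl)oxazol-4-yl]boronic acid
Product: 18 (3S,4R,5S)-3,4,5-tris(tert-butyldimethylsilyloxy)-1-[2-(oxazol-5-ylmethyl)oxazol-4-yl]hexan-1-one
Conditions: Pd2(dba)3 (cat.), tri(2-furyl)phosphine, Cu(O2C-C4H3S) (copper thiophene-2-carboxylate), THF, 50 °C, Ar
Reagents that add atoms: none
Why: Zerovalent palladium inserts into the acyl C–S bond of 11; the monovalent copper carboxylate then binds the thiolate sulfur while its carboxylate oxygen coordinates boron, so the oxazol-4-yl group passes to divalent palladium and reductive elimination forms the C1–C4 (ring A) bond as a ketone. The closest known reaction type is the Liebeskind–Srogl thioester–boronic acid ketone synthesis. No ring is closed and no stereocentre is made; C3, C4 and C5 are spectators. The step needs acyl transfer without β-elimination of the C3 silyloxy group and without touching the acidic bridging CH2 or ring B C2–H, which the absence of any base secures. It also needs boron transfer to outrun protodeboronation next to the ring A nitrogen, which the free boronic acid, used in excess, and the weakly basic oxazole nitrogen should allow.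

Step 12
Reactants: 18 (3S,4R,5S)-3,4,5-tris(tert-butyldimethylsilyloxy)-1-[2-(oxazol-5-ylmethyl)oxazol-4-yl]hexan-1-one
Product: 19 (1R,3S,4R,5S)-3,4,5-tris(tert-butyldimethylsilyloxy)-1-[2-(oxazol-5-ylmethyl)oxazol-4-yl]hexan-1-ol
Conditions: RuCl(p-cymene)[(R,R)-TsDPEN] (cat.), HCO2H/Et3N (5:2), EtOAc, rt
Reagents that add atoms: none
Why: In this Noyori–Ikariya asymmetric transfer hydrogenation the (R,R)-ligated ruthenium hydride places the oxazolyl group under its arene ligand and should deliver hydride to the face that gives the (1R)-carbinol, overriding the remote C3 centre.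

Step 13
Reactants: 19 (1R,3S,4R,5S)-3,4,5-tris(tert-butyldimethylsilyloxy)-1-[2-(oxazol-5-ylmethyl)oxazol-4-yl]hexan-1-ol; 20 13-methyltetradecanoic acid
Product: 21 (1R,3S,4R,5S)-3,4,5-tris(tert-butyldimethylsilyloxy)-1-[2-(oxazol-5-ylmethyl)oxazol-4-yl]hexyl 13-methyltetradecanoate
Conditions: DCC, DMAP, CH2Cl2, rt
Reagents that add atoms: none
Why: Steglich esterification acylates the only free hydroxyl at oxygen, so C1 keeps its configuration.

Step 14
Reactants: 21 (1R,3S,4R,5S)-3,4,5-tris(tert-butyldimethylsilyloxy)-1-[2-(oxazol-5-ylmethyl)oxazol-4-yl]hexyl 13-methyltetradecanoate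
Product: 22 (1R,3S,4R,5S)-3,4,5-trihydroxy-1-[2-(oxazol-5-ylmethyl)oxazol-4-yl]hexyl 13-methyltetradecanoate
Conditions: 48% aq. HF, MeCN, 0 °C to rt
Reagents that add atoms: none
Why: Acidic fluoride desilylation should cleave the three TBS ethers while the ester and both oxazoles survive, and the non-basic medium disfavours acyl shift from O1 to O3.

Compound list
1 | L-fucose (open-chain form drawn) | O=C[C@@H](O)[C@H](O)[C@H](O)[C@H](C)O | starting material
2 | 1,2,3,4-tetra-O-acetyl-L-fucopyranose (anomeric mixture) | C[C@@H]1OC(OC(C)=O)[C@@H](OC(C)=O)[C@H](OC(C)=O)[C@@H]1OC(C)=O | intermediate (not isolated)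
3 | 2,3,4-tri-O-acetyl-α-L-fucopyranosyl bromide | C[C@@H]1O[C@@H](Br)[C@@H](OC(C)=O)[C@H](OC(C)=O)[C@@H]1OC(C)=O | intermediate (not isolated)
4 | 3,4-di-O-acetyl-L-fucal | C[C@@H]1OC=C[C@H](OC(C)=O)[C@@H]1OC(C)=O | intermediate
5 | L-fucal | C[C@@H]1OC=C[C@H](O)[C@@H]1O | intermediate
6 | 2-deoxy-L-fucose (open-chain form drawn) | O=CC[C@H](O)[C@H](O)[C@H](C)O | intermediate (not isolated)
7 | 2-deoxy-L-fucose propane-1,3-diyl dithioacetal, (2S,3R,4S)-5-(1,3-dithian-2-yl)pentane-2,3,4-triol | C1CSC(SC1)C[C@H](O)[C@H](O)[C@H](C)O | intermediate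
8 | 3,4,5-tri-O-(tert-butyldimethylsilyl)-2-deoxy-L-fucose propane-1,3-diyl dithioacetal | C1CSC(SC1)C[C@H](O[Si](C)(C)C(C)(C)C)[C@H](O[Si](C)(C)C(C)(C)C)[C@H](C)O[Si](C)(C)C(C)(C)C | intermediate
9 | (3S,4R,5S)-3,4,5-tris(tert-butyldimethylsilyloxy)hexanal | O=CC[C@H](O[Si](C)(C)C(C)(C)C)[C@H](O[Si](C)(C)C(C)(C)C)[C@H](C)O[Si](C)(C)C(C)(C)C | intermediate
10 | (3S,4R,5S)-3,4,5-tris(tert-butyldimethylsilyloxy)hexanoic acid | OC(=O)C[C@H](O[Si](C)(C)C(C)(C)C)[C@H](O[Si](C)(C)C(C)(C)C)[C@H](C)O[Si](C)(C)C(C)(C)C | intermediate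
11 | S-ethyl (3S,4R,5S)-3,4,5-tris(tert-butyldimethylsilyloxy)hexanethioate | CCSC(=O)C[C@H](O[Si](C)(C)C(C)(C)C)[C@H](O[Si](C)(C)C(C)(C)C)[C@H](C)O[Si](C)(C)C(C)(C)C | intermediate
12 | 5-(chloromethyl)oxazole | ClCc1cnco1 | starting material
13 | 2,4-dibromooxazole | Brc1coc(Br)n1 | starting material
14 | (oxazol-5-ylmethyl)zinc chloride | Cl[Zn]Cc1cnco1 | intermediate (not isolated)
15 | 4-bromo-2-(oxazol-5-ylmethyl)oxazole | Brc1coc(Cc2cnco2)n1 | intermediate
16 | 2-(oxazol-5-ylmethyl)-4-(4,4,5,5-tetramethyl-1,3,2-dioxaborolan-2-yl)oxazole | CC1(C)OB(OC1(C)C)c1coc(Cc2cnco2)n1 | intermediate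
17 | [2-(oxazol-5-ylmethyl)oxazol-4-yl]boronic acid | OB(O)c1coc(Cc2cnco2)n1 | intermediate
18 | (3S,4R,5S)-3,4,5-tris(tert-butyldimethylsilyloxy)-1-[2-(oxazol-5-ylmethyl)oxazol-4-yl]hexan-1-one | O=C(C[C@H](O[Si](C)(C)C(C)(C)C)[C@H](O[Si](C)(C)C(C)(C)C)[C@H](C)O[Si](C)(C)C(C)(C)C)c1coc(Cc2cnco2)n1 | intermediate
19 | (1R,3S,4R,5S)-3,4,5-tris(tert-butyldimethylsilyloxy)-1-[2-(oxazol-5-ylmethyl)oxazol-4-yl]hexan-1-ol | O[C@H](C[C@H](O[Si](C)(C)C(C)(C)C)[C@H](O[Si](C)(C)C(C)(C)C)[C@H](C)O[Si](C)(C)C(C)(C)C)c1coc(Cc2cnco2)n1 | intermediate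
20 | 13-methyltetradecanoic acid | CC(C)CCCCCCCCCCCC(=O)O | starting material
21 | (1R,3S,4R,5S)-3,4,5-tris(tert-butyldimethylsilyloxy)-1-[2-(oxazol-5-ylmethyl)oxazol-4-yl]hexyl 13-methyltetradecanoate | CC(C)CCCCCCCCCCCC(=O)O[C@H](C[C@H](O[Si](C)(C)C(C)(C)C)[C@H](O[Si](C)(C)C(C)(C)C)[C@H](C)O[Si](C)(C)C(C)(C)C)c1coc(Cc2cnco2)n1 | intermediate
22 | (1R,3S,4R,5S)-3,4,5-trihydroxy-1-[2-(oxazol-5-ylmethyl)oxazol-4-yl]hexyl 13-methyltetradecanoate | CC(C)CCCCCCCCCCCC(=O)O[C@H](C[C@H](O)[C@H](O)[C@H](C)O)c1coc(Cc2cnco2)n1 | target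

Total step count: 14
Longest linear sequence: 11 steps (steps 1 to 7, then 11 to 14); steps 8 to 10 form the convergent branch.

Steps most likely to fail

Step 11. The boronic acid may lose boron by protodeboronation at the carbon next to the ring A nitrogen, or transfer its oxazolyl group too slowly, so that the thioester is left unconsumed. The fallback replaces boron by tin and also bypasses steps 9 and 10. It sets out from bromide 15, which with hexabutylditin and Pd(PPh3)4 in toluene at 100 °C should give 2-(oxazol-5-ylmethyl)-4-(tributylstannyl)oxazole F1. F1 and thioester 11 are then coupled with Pd2(dba)3, tri(2-furyl)phosphine and copper diphenylphosphinate, Cu(O2PPh2), in THF. This is the organostannane variant of the neutral thioester ketone synthesis, and it returns to the route at ketone 18.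

Step 12. Facial selectivity may be poor if the C3 silyloxy centre is mismatched with the catalyst, or the ring A nitrogen may slow the catalyst by coordination. The fallback gives up catalyst control and corrects C1 afterwards. It sets out from ketone 18, which NaBH4 in MeOH at low temperature should reduce to both C1 epimers. Alcohol 19 is separated by chromatography and continues through step 13. The (1S)-alcohol F2 is esterified with acid 20 under Mitsunobu conditions (PPh3, DIAD, THF, 0 °C to rt) with inversion at C1, which returns to the route at ester 21.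

Step 8. The two C–Br bonds of 13 may not be discriminated well enough (double coupling), or the heterobenzylic chloride may homocouple during zinc insertion. The fallback reverses the polarity so that ring A carries only one halogen. It sets out from chloride 12 and purchased 4-bromooxazole F3. F3 is zincated at its most acidic position, C2, with TMPZnCl·LiCl in THF at rt to give (4-bromooxazol-2-yl)zinc chloride F4. Negishi coupling of F4 with the benzylic-type chloride 12 under Pd(PPh3)4 returns to the route at bromide 15.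

Further compounds
F1 | step 11 | 2-(oxazol-5-ylmethyl)-4-(tributylstannyl)oxazole | CCCC[Sn](CCCC)(CCCC)c1coc(Cc2cnco2)n1
F2 | step 12 | (1S,3S,4R,5S)-3,4,5-tris(tert-butyldimethylsilyloxy)-1-[2-(oxazol-5-ylmethyl)oxazol-4-yl]hexan-1-ol | O[C@@H](C[C@H](O[Si](C)(C)C(C)(C)C)[C@H](O[Si](C)(C)C(C)(C)C)[C@H](C)O[Si](C)(C)C(C)(C)C)c1coc(Cc2cnco2)n1
F3 | step 8 | 4-bromooxazole (purchased) | Brc1cocn1
F4 | step 8 | (4-bromooxazol-2-yl)zinc chloride | Cl[Zn]c1nc(Br)co1
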